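**The charge.** A millimole of substrate takes up two millimoles of partner on its way to intermediate E, whether it goes through intermediates A and B or through intermediates C and D.

| setting | dusk | autumn | spring |
|---|---|---|---|
| substrate | 10 mM | 10 mM | 10 mM |
| partner | 44.0 mM | 11.0 mM | 22.0 mM |
| capture agent | 3.00 mM | 3.00 mM | 3.00 mM |
| time | 6.0 min | 6.0 min | 6.0 min |

    substrate → intermediate C (k1 = 0.00302 s⁻¹)
    capture agent + intermediate C → trapped intermediate (k2 = 0.273 L mol⁻¹ s⁻¹)
    partner + intermediate A → intermediate B (k3 = 2.09 L mol⁻¹ s⁻¹)
    partner + intermediate D ⇌ intermediate E (K4 = 1300 L mol⁻¹, k4 = 1.18 L mol⁻¹ s⁻¹)
    partner + intermediate C → intermediate D (k5 = 1.46 L mol⁻¹ s⁻¹)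
    intermediate B → intermediate E (k6 = 0.251 s⁻¹)
    intermediate C → product (k7 = 0.0129 s⁻¹)
    substrate + partner → intermediate A (k8 = 7.29 L mol⁻¹ s⁻¹)

- which of these there is most of at the end, counted by the substrate in it, dusk (product / intermediate E / trapped intermediate / intermediate D / intermediate A)
- which of these there is most of at the end, counted by the substrate in it, autumn (product / intermediate E / trapped intermediate / intermediate D / intermediate A)
- which of these there is most of at the end, counted by the substrate in it, spring (product / intermediate E / trapped intermediate / intermediate D / intermediate A)
- how much there is at the end of the one of these that leads, in percent of the substrate charged: dusk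
- how much there is at the end of the one of these that leads, in percent of the substrate charged: autumn
- how much there is at the end of the one of these that leads, in percent of the substrate charged: spring

**Bench rule.** I count partner per substrate: 4.40 at dusk, 2.20 in spring, 1.10 in autumn. The rule says partner serves substrate first and intermediate A second. Dusk and spring stand above two, so I expect intermediate E to lead there. In autumn, at the charged partner, substrate meets partner 26.6 times faster than it leaks to intermediate C. That ratio falls as partner falls, but I leave the leak out of this reckoning as a simplification. The half-life of substrate with partner as charged, 0.14 min, is short against the time. The rule then leaves intermediate A at two minus the count, 90.0 %.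

**The border.** The rule needs the first addition finished before the second begins. The test is the selectivity factor, the rate constant of substrate with partner over that of intermediate A with partner: 3.49. That is a small ratio. With intermediate A at the first answer, the two draw partner equally once substrate is down to 25.8 % of its charge. So the rule fails in autumn, and I go round again.

**Second round.** Integrating the competition gives a curve. The share of intermediate A is the substrate share raised to the inverse factor, minus the substrate share, over one minus the inverse factor. From 25.8 % the curve gives 58.9 %. The partner balance then leaves substrate at 15.6 %, and the curve returns 60.4 %. I commit to intermediate A leading autumn at 60.4 %.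

**The forecast.** It names intermediate E at dusk, intermediate A in autumn and intermediate E in spring, at 96 %, 59 % and 84 %. Its grounds for autumn are these: "11 mM runs out with most material stranded at A". Its autumn figure differs from mine by 1.4 percentage points.

**The flask.** Dusk gives intermediate E at 96.7 %, spring intermediate E at 83.5 %, and autumn intermediate A at 53.5 %. The leaders are as forecast, and the dusk and spring figures lie within tolerance. The autumn figure stands 5.5 points below the forecast and 6.9 points below my reckoning. At that point autumn still holds 3.41 % of its substrate and 1.32 % of its partner. With that partner, the autumn addition to substrate runs at 0.350 of the leak, slower than the leak, and autumn holds 10.1 % of product.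

**The neighbour.** A flask like dusk, but with 18 mM of partner, counts 1.80 partners per substrate. The first answer for intermediate A is 20.0 %. Here I run the curve backwards with the factor 3.49, which leaves substrate at 0.112 %. The balance then returns 19.8 % for intermediate A. The flask holds 68.2 % of intermediate E, 14.3 % of intermediate D and 14.7 % of intermediate A.

The numbers of this flask were drawn at random within sensible limits; no experiment stands behind them.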